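You must decide first whether to book E as a bystander or as a reagent that takes one X out of the charge for each E put in. I book it as the reagent, a choice that the earlier readings leave open.

| flask | X | E | remark | time |
|---|---|---|---|---|
| oak | 2 M | 0.0048 M | run made earlier |  |
| alder | 2 M | 0.038 M | run made earlier |  |
| north-west | 2.0 M | 0.00400 M |  | 40 h |
| north | 2.0 M | 0.0120 M |  | 40 h |
| east | 2.0 M | 0.0300 M |  | 40 h |
| south | 2.0 M | 0.100 M |  | 40 h |
| north-east | 2.0 M | 0.300 M |  | 40 h |

| run | time / h | J / % |
|---|---|---|
| oak | 4.00 | 25.6 |
| oak | 10.0 | 43.8 |
| oak | 20.0 | 47.7 |
| oak | 30.0 | 41.1 |
| alder | 8.00 | 39.4 |
| alder | 15.0 | 48.8 |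
| alder | 20.0 | 48.0 |
| alder | 30.0 | 40.1 |

(scatter of a reading: 0.5 percentage points)

* amount of J at the end, in percent of the X charged for north-west, north, east, south, north-east, in this order
* the shape of the row from first to last (hardly changes / rises, then falls / falls all the way / falls, then rises / rises all the way)

- "hardly changes" means that all values lie within two and a half points (for a concentration: within two and a half percent of the largest)

Two numbers here seem not to go together: alder held 7.92 times the E of oak, yet at 20.0 h oak read 47.7% and alder 48.0%. Treat E as a correction to the charge and the conflict goes. E charged over X charged is 0.00240 in oak, 0.0190 in alder and 0.150 in north-east. This ratio, the diverted share, is the part of the charge that E, as limiting reagent of a side step, takes off the road to J once it has reacted to the end, and in my reckoning J at a given time is scaled by one minus the share.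

Between oak and alder that scaling moves a reading by 0.79 percentage points, while each reading scatters by 0.5 points, and oak minus alder came to −0.3 points at 20.0 h and 1 point at 30.0 h. So the two curves can coincide within their scatter with E at work.

For 40 h I let the mean of the two runs fall from 30.0 h by the factor it lost over the same interval before, which gives a level of 34.4%. With a share of 0.00200, north-west then holds 34.3% and north-east 29.2%, a fall of 5.1 points. The share grows along the row, so I commit to J falling at each step.

The forecast prints 30.5% from north-west to north-east, shape hardly changes, on the ground that “E has no visible effect on either step between 0.005 and 0.04 M”, and there my reckoning parts from it.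

The flasks give 32.1%, 31.9%, 31.7%, 30.6% and 27.6%, so the row falls all the way, by 4.5 points against my 5.1 points, from a level lower than mine.

J → Z (k = 0.0370 h⁻¹); X ⇌ J + G (K = 10.0 M, k = 0.0800 h⁻¹); X + E → L (k = 0.0880 M⁻¹ h⁻¹) In north-east at 40.0 h, L stands at 13.1% of the X charged, beside a diverted share of 0.150. Now put the share to south, where it is 0.0500: scaling the north-west value by one minus the share, over one minus the north-west share, gives 30.6%, and south stands at 30.6%.

The numbers in the tables are calculated from invented constants; scatter was added.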